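**Retrosynthetic overview**

1. Target numbering: C1 ketone, C2(OH)Me, C3 sec-butyl, C4(Me)(acyl), C4a–H, C5 Me, C6, C7(OH)Me, C8, C8a–OH. Ring A = C1–C4, C4a, C8a; ring B = C4a, C5–C8, C8a.
2. Late stage: the (E)-β-methoxy enone comes from MeOH addition to an ynone made from a C4 formyl group. The C1 ketone, C2–OH and C8a–OH come from the C1=C2 alkene of a Diels–Alder adduct (singlet-oxygen ene shift, hydroxyl-directed dihydroxylation, oxidation).
3. Rings A and B close together in an intramolecular Diels–Alder reaction (C3–C4 and C4a–C8a) of an (E,E,E)-trienal whose C5–C8 tether carries the C5 and C7 stereocentres.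
4. That tether is made as a temporary cyclohexanone: amine-catalysed Michael addition (C5–C6) and desymmetrising aldol (C7–C8) of acetone with (E)-pent-3-en-2-one, later cut across C4a–C8a by ozonolysis. Enabling feature: in ring B the C7 methyl carbinol lies 1,3 to C8a and 1,5 to it through C6–C5–C4a, so with C8a as a carbonyl ring B is an aldol plus Michael retron, and the open diketone is mirror-symmetric about C5.
5. Order of ring formation: temporary six-membered ring holding all ring B carbons (step 1), opened in step 5; rings A and B together in step 11.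

Key step: step 1

Remark: the catalyst is written as 9-amino-9-deoxy-epi-quinidine; of the two available pseudo-enantiomeric cinchona amines, the one that delivers the (3R,5R)-ketol is meant.
Remark: locants in the Why lines are those of the target.

**Route**

Step 1
Reactants: 1 acetone; 2 (E)-pent-3-en-2-one
Product: 4 (3R,5R)-3-hydroxy-3,5-dimethylcyclohexan-1-one, via 4-methylheptane-2,6-dione 3 (not isolated)
Conditions: acetone (solvent), 9-amino-9-deoxy-epi-quinidine (20 mol %), CF3CO2H (40 mol %), 0 °C to rt, stopped before dehydration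
Reagents that add atoms: none
Why: Robinson-type formal (4+2) annulation under primary-amine catalysis, stopped at the ketol: the enamine of acetone adds to the iminium-activated enone (Michael, C5–C6) to give the mirror-symmetric diketone 3, and the same chiral amine then turns one of its two enantiotopic acetyl groups into an enamine whose methyl carbon (C8) attacks the other carbonyl (C7) in an intramolecular aldol (C7–C8). The closest known reaction types are the amine-catalysed Michael addition of acetone to enones and the amine-catalysed desymmetrising aldol cyclisation of 4-substituted heptane-2,6-diones (Hajos–Parrish-type). The single ring closes by a 6-(enolendo)-exo-trig aldol through a chair. Both new stereocentres arise in that aldol: the choice between the two acetyl arms fixes C5 and the carbonyl face attacked fixes C7, both under catalyst control, while the chair with the C5 methyl equatorial places the C7 methyl equatorial and the hydroxyl axial (methyls cis). The step needs enantiotopic-group selection (cinchona primary amine), cis diastereoselection (chair closure; the cis ketol should also be the more stable isomer) and arrest before dehydration (low temperature, weak acid co-catalyst); there is no regiochemical issue because both ends of 3 are identical.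

Step 2
Reactants: 4 (3R,5R)-3-hydroxy-3,5-dimethylcyclohexan-1-one
Product: 5 (3R,5R)-3,5-dimethyl-3-[(triethylsilyl)oxy]cyclohexan-1-one
Conditions: Et3SiOTf, 2,6-lutidine, CH2Cl2, −78 to 0 °C
Reagents that add atoms: triethylsilyl trifluoromethanesulfonate, CC[Si](CC)(CC)OS(=O)(=O)C(F)(F)F
Why: Silylation of the tertiary alcohol with the silyl triflate blocks retro-aldol opening of the ketol in the enolate chemistry that follows and later keeps the C7 oxygen away from the dienophile.

Step 3
Reactants: 5 (3R,5R)-3,5-dimethyl-3-[(triethylsilyl)oxy]cyclohexan-1-one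
Product: 6 (3R,5R)-3,5-dimethyl-5-[(triethylsilyl)oxy]cyclohex-1-en-1-yl trifluoromethanesulfonate
Conditions: LiN(i-Pr)2, THF, −78 °C; then PhNTf2, −78 to 0 °C
Reagents that add atoms: N-phenylbis(trifluoromethanesulfonimide), O=S(=O)(N(c1ccccc1)S(=O)(=O)C(F)(F)F)C(F)(F)F
Why: Kinetic deprotonation should occur at the methylene next to the C5 methine and not at the neopentyl-type methylene beside the quaternary silyloxy carbon, as with 3,3,5-trisubstituted cyclohexanones; O-triflation of the enolate fixes the double bond between the future C4a and C8a.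

Step 4
Reactants: 6 (3R,5R)-3,5-dimethyl-5-[(triethylsilyl)oxy]cyclohex-1-en-1-yl trifluoromethanesulfonate
Product: 7 triethyl{[(1S,5R)-1,5-dimethylcyclohex-3-en-1-yl]oxy}silane
Conditions: Pd(OAc)2 (5 mol %), PPh3 (10 mol %), HCO2H, Bu3N, DMF, 60 °C
Reagents that add atoms: none
Why: Palladium-catalysed formate reduction of an enol triflate (oxidative addition, hydride transfer from formate, reductive elimination) gives the cyclohexene without touching either stereocentre.

Step 5
Reactants: 7 triethyl{[(1S,5R)-1,5-dimethylcyclohex-3-en-1-yl]oxy}silane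
Product: 8 (2R,4R)-2,4-dimethyl-4-[(triethylsilyl)oxy]hexanedial
Conditions: O3, CH2Cl2, −78 °C; then PPh3, −78 °C to rt
Reagents that add atoms: ozone, [O-][O+]=O
Why: Ozonolysis with reductive work-up cuts the temporary ring exactly across the future C4a–C8a bond and releases both carbons as aldehydes; the C5 centre is now α to an aldehyde, so 8 should be used at once.

Step 6
Reactants: 9 (2S)-2-methylbutan-1-ol; 10 ethyl 2-(triphenyl-λ5-phosphanylidene)propanoate
Product: 12 ethyl (2E,4S)-2,4-dimethylhex-2-enoate, via (2S)-2-methylbutanal 11 (not isolated)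
Conditions: 2-iodoxybenzoic acid (IBX), DMSO, rt, ylide 10 present from the start
Reagents that add atoms: none
Why: Tandem oxidation–Wittig reaction traps the volatile, configurationally labile α-branched aldehyde as it forms, and the stabilised α-methyl ylide should give the (E)-trisubstituted enoate.

Step 7
Reactants: 12 ethyl (2E,4S)-2,4-dimethylhex-2-enoate
Product: 13 (2E,4S)-2,4-dimethylhex-2-en-1-ol
Conditions: i-Bu2AlH (2.2 equiv), CH2Cl2, −78 °C; aq. potassium sodium tartrate
Reagents that add atoms: none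
Why: 1,2-Reduction of the enoate by the aluminium hydride gives the allylic alcohol with the alkene geometry unchanged.

Step 8
Reactants: 13 (2E,4S)-2,4-dimethylhex-2-en-1-ol
Product: 14 diethyl [(2E,4S)-2,4-dimethylhex-2-en-1-yl]phosphonate
Conditions: ZnI2 (1.5 equiv), P(OEt)3 (3 equiv), toluene, 110 °C
Reagents that add atoms: triethyl phosphite, CCOP(OCC)OCC
Why: One-flask conversion of an allylic alcohol into its phosphonate: ZnI2 turns the alcohol into the allylic iodide, which undergoes Michaelis–Arbuzov reaction at the primary carbon with retention of the (E)-alkene.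

Step 9
Reactants: 8 (2R,4R)-2,4-dimethyl-4-[(triethylsilyl)oxy]hexanedial; 14 diethyl [(2E,4S)-2,4-dimethylhex-2-en-1-yl]phosphonate
Product: 15 (2R,4S,6E,8E,10S)-2,4,8,10-tetramethyl-4-[(triethylsilyl)oxy]dodeca-6,8-dienal
Conditions: 14, n-BuLi (1.0 equiv), THF, −78 °C; then 8, −78 to −20 °C
Reagents that add atoms: none
Why: Horner–Wadsworth–Emmons olefination with the allylic phosphonate anion should give the new (E)-alkene and hence the (E,E)-diene; one equivalent at low temperature should react at the unhindered CH2–CHO (C8a) and leave the α-branched C4a aldehyde.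

Step 10
Reactants: 15 (2R,4S,6E,8E,10S)-2,4,8,10-tetramethyl-4-[(triethylsilyl)oxy]dodeca-6,8-dienal; 16 2-(triphenyl-λ5-phosphanylidene)propanal
Product: 17 (2E,4R,6S,8E,10E,12S)-2,4,6,10,12-pentamethyl-6-[(triethylsilyl)oxy]tetradeca-2,8,10-trienal
Conditions: toluene, 80 °C
Reagents that add atoms: none
Why: Wittig reaction of the remaining α-branched aldehyde with the stabilised formyl ylide should give the (E)-2-methyl enal (the dienophile) under neutral conditions that spare the C5 centre.

Step 11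
Reactants: 17 (2E,4R,6S,8E,10E,12S)-2,4,6,10,12-pentamethyl-6-[(triethylsilyl)oxy]tetradeca-2,8,10-trienal
Product: 18 (1R,2S,4aR,6R,8R,8aS)-2-[(2S)-butan-2-yl]-1,3,6,8-tetramethyl-6-[(triethylsilyl)oxy]-1,2,4a,5,6,7,8,8a-octahydronaphthalene-1-carbaldehyde
Conditions: Me2AlCl (1.2 equiv), CH2Cl2, −78 to −20 °C
Reagents that add atoms: none
Why: Lewis-acid-promoted type 1 intramolecular Diels–Alder reaction forms C3–C4 and C4a–C8a and closes rings A and B together; the tether takes the chair already seen in ketol 4 (C5 and C7 methyls equatorial, silyloxy axial) and the aluminium-bound formyl group is endo, so the (E)-enal and (E,E)-diene geometries translate into the trans ring fusion, C4 (methyl and formyl on opposite faces), C3, C4a and C8a in one event.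

Step 12
Reactants: 18 (1R,2S,4aR,6R,8R,8aS)-2-[(2S)-butan-2-yl]-1,3,6,8-tetramethyl-6-[(triethylsilyl)oxy]-1,2,4a,5,6,7,8,8a-octahydronaphthalene-1-carbaldehyde
Product: 20 (1R,2R,3R,6R,8R,8aS)-2-[(2S)-butan-2-yl]-3-hydroxy-1,3,6,8-tetramethyl-6-[(triethylsilyl)oxy]-1,2,3,5,6,7,8,8a-octahydronaphthalene-1-carbaldehyde, via C2 hydroperoxide 19 (not isolated)
Conditions: O2, meso-tetraphenylporphyrin (cat.), visible light, CH2Cl2, 0 °C; then PPh3
Reagents that add atoms: dioxygen, O=O
Why: Schenck ene reaction: singlet oxygen should add to the tertiary alkene carbon C2 on the face opposite the pseudo-axial sec-butyl group and take the pseudo-axial allylic C8a–H on that same face, moving the double bond to C1=C8a; PPh3 reduces the hydroperoxide to the tertiary alcohol.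

Step 13
Reactants: 20 (1R,2R,3R,6R,8R,8aS)-2-[(2S)-butan-2-yl]-3-hydroxy-1,3,6,8-tetramethyl-6-[(triethylsilyl)oxy]-1,2,3,5,6,7,8,8a-octahydronaphthalene-1-carbaldehyde
Product: 21 (1S,2R,3S,4S,4aR,6R,8R,8aR)-2-[(2S)-butan-2-yl]-3,4,4a-trihydroxy-1,3,6,8-tetramethyl-6-[(triethylsilyl)oxy]decahydronaphthalene-1-carbaldehyde
Conditions: OsO4 (1.05 equiv), TMEDA, CH2Cl2, −78 °C; then aq. Na2SO3, rt
Reagents that add atoms: osmium tetroxide, O=[Os](=O)(=O)=O
Why: Hydrogen-bond-directed dihydroxylation: the OsO4–diamine complex is delivered by the allylic C2 hydroxyl to its own face, so the C1 and C8a hydroxyls end up cis to it and the trans ring fusion (C8a–OH anti to C4a–H) results.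

Step 14
Reactants: 21 (1S,2R,3S,4S,4aR,6R,8R,8aR)-2-[(2S)-butan-2-yl]-3,4,4a-trihydroxy-1,3,6,8-tetramethyl-6-[(triethylsilyl)oxy]decahydronaphthalene-1-carbaldehyde
Product: 23 (1S,2S,3R,4S,4aR,5R,7R,8aR)-3-[(2S)-butan-2-yl]-4-(1-hydroxyprop-2-yn-1-yl)-2,4,5,7-tetramethyldecahydronaphthalene-1,2,7,8a-tetrol (carbinol epimers), via silyl-protected propargylic alcohol 22 (not isolated)
Conditions: HC≡CMgBr (6 equiv), THF, −40 to 0 °C; then 1 M HCl, THF/MeOH, rt
Reagents that add atoms: ethynylmagnesium bromide, C#C[Mg]Br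
Why: Grignard addition to the only carbonyl group (the triol is carried as its magnesium alkoxides), followed by acidic work-up that cleaves the tertiary silyl ether; the new carbinol centre is oxidised away in the next step.

Step 15
Reactants: 23 (1S,2S,3R,4S,4aR,5R,7R,8aR)-3-[(2S)-butan-2-yl]-4-(1-hydroxyprop-2-yn-1-yl)-2,4,5,7-tetramethyldecahydronaphthalene-1,2,7,8a-tetrol
Product: 24 (2S,3R,4S,4aR,5R,7R,8aR)-3-[(2S)-butan-2-yl]-2,7,8a-trihydroxy-2,4,5,7-tetramethyl-4-(prop-2-ynoyl)octahydronaphthalen-1(2H)-one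
Conditions: IBX (4 equiv), DMSO, rt
Reagents that add atoms: none
Why: IBX should oxidise the two secondary alcohols (C1–OH and the propargylic carbinol) to ketones and leave the three tertiary alcohols; it converts 1,2-diols into α-ketols without C–C cleavage.

Step 16
Reactants: 24 (2S,3R,4S,4aR,5R,7R,8aR)-3-[(2S)-butan-2-yl]-2,7,8a-trihydroxy-2,4,5,7-tetramethyl-4-(prop-2-ynoyl)octahydronaphthalen-1(2H)-one
Product: 25 (2S,3R,4S,4aR,5R,7R,8aR)-3-[(2S)-butan-2-yl]-2,7,8a-trihydroxy-4-[(2E)-3-methoxyprop-2-enoyl]-2,4,5,7-tetramethyloctahydronaphthalen-1(2H)-one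
Conditions: MeOH, DABCO (10 mol %), 0 °C to rt
Reagents that add atoms: methanol, CO
Why: Amine-catalysed conjugate addition of methanol to the terminal ynone should give the thermodynamically favoured (E)-β-methoxy enone; the C1 ketone has no α-hydrogen and the tertiary alcohols do not compete with the solvent.

**Compound list**

1 | acetone | CC(C)=O | starting material
2 | (E)-pent-3-en-2-one | C/C=C/C(C)=O | starting material
3 | 4-methylheptane-2,6-dione | CC(=O)CC(C)CC(C)=O | intermediate
4 | (3R,5R)-3-hydroxy-3,5-dimethylcyclohexan-1-one | C1[C@H](C)C[C@@](C)(O)CC1=O | intermediate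
5 | (3R,5R)-3,5-dimethyl-3-[(triethylsilyl)oxy]cyclohexan-1-one | C1[C@H](C)C[C@@](C)(O[Si](CC)(CC)CC)CC1=O | intermediate
6 | (3R,5R)-3,5-dimethyl-5-[(triethylsilyl)oxy]cyclohex-1-en-1-yl trifluoromethanesulfonate | C1[C@H](C)C[C@@](C)(O[Si](CC)(CC)CC)CC=1OS(=O)(=O)C(F)(F)F | intermediate
7 | triethyl{[(1S,5R)-1,5-dimethylcyclohex-3-en-1-yl]oxy}silane | C1[C@H](C)C[C@@](C)(O[Si](CC)(CC)CC)CC=1 | intermediate
8 | (2R,4R)-2,4-dimethyl-4-[(triethylsilyl)oxy]hexanedial | O=C[C@H](C)C[C@@](C)(O[Si](CC)(CC)CC)CC=O | intermediate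
9 | (2S)-2-methylbutan-1-ol | CC[C@H](C)CO | starting material
10 | ethyl 2-(triphenyl-λ5-phosphanylidene)propanoate | CCOC(=O)C(C)=P(c1ccccc1)(c1ccccc1)c1ccccc1 | starting material
11 | (2S)-2-methylbutanal | CC[C@H](C)C=O | intermediate
12 | ethyl (2E,4S)-2,4-dimethylhex-2-enoate | CC[C@H](C)/C=C(\C)C(=O)OCC | intermediate
13 | (2E,4S)-2,4-dimethylhex-2-en-1-ol | CC[C@H](C)/C=C(\C)CO | intermediate
14 | diethyl [(2E,4S)-2,4-dimethylhex-2-en-1-yl]phosphonate | CC[C@H](C)/C=C(\C)CP(=O)(OCC)OCC | intermediate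
15 | (2R,4S,6E,8E,10S)-2,4,8,10-tetramethyl-4-[(triethylsilyl)oxy]dodeca-6,8-dienal | O=C[C@H](C)C[C@@](C)(O[Si](CC)(CC)CC)C/C=C/C(/C)=C/[C@@H](C)CC | intermediate
16 | 2-(triphenyl-λ5-phosphanylidene)propanal | CC(C=O)=P(c1ccccc1)(c1ccccc1)c1ccccc1 | starting material
17 | (2E,4R,6S,8E,10E,12S)-2,4,6,10,12-pentamethyl-6-[(triethylsilyl)oxy]tetradeca-2,8,10-trienal | O=C/C(C)=C/[C@H](C)C[C@@](C)(O[Si](CC)(CC)CC)C/C=C/C(/C)=C/[C@@H](C)CC | intermediate
18 | (1R,2S,4aR,6R,8R,8aS)-2-[(2S)-butan-2-yl]-1,3,6,8-tetramethyl-6-[(triethylsilyl)oxy]-1,2,4a,5,6,7,8,8a-octahydronaphthalene-1-carbaldehyde | CC[C@H](C)[C@@H]1[C@](C)(C=O)[C@H]2[C@H](C)C[C@@](C)(O[Si](CC)(CC)CC)C[C@@H]2C=C1C | intermediate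
19 | (1R,2R,3R,6R,8R,8aS)-2-[(2S)-butan-2-yl]-3-hydroperoxy-1,3,6,8-tetramethyl-6-[(triethylsilyl)oxy]-1,2,3,5,6,7,8,8a-octahydronaphthalene-1-carbaldehyde | CC[C@H](C)[C@@H]1[C@](C)(C=O)[C@H]2[C@H](C)C[C@@](C)(O[Si](CC)(CC)CC)CC2=C[C@@]1(C)OO | intermediate
20 | (1R,2R,3R,6R,8R,8aS)-2-[(2S)-butan-2-yl]-3-hydroxy-1,3,6,8-tetramethyl-6-[(triethylsilyl)oxy]-1,2,3,5,6,7,8,8a-octahydronaphthalene-1-carbaldehyde | CC[C@H](C)[C@@H]1[C@](C)(C=O)[C@H]2[C@H](C)C[C@@](C)(O[Si](CC)(CC)CC)CC2=C[C@@]1(C)O | intermediate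
21 | (1S,2R,3S,4S,4aR,6R,8R,8aR)-2-[(2S)-butan-2-yl]-3,4,4a-trihydroxy-1,3,6,8-tetramethyl-6-[(triethylsilyl)oxy]decahydronaphthalene-1-carbaldehyde | CC[C@H](C)[C@@H]1[C@](C)(C=O)[C@H]2[C@H](C)C[C@@](C)(O[Si](CC)(CC)CC)C[C@]2(O)[C@@H](O)[C@@]1(C)O | intermediate
22 | (1S,2S,3R,4S,4aR,5R,7R,8aR)-3-[(2S)-butan-2-yl]-4-(1-hydroxyprop-2-yn-1-yl)-2,4,5,7-tetramethyl-7-[(triethylsilyl)oxy]decahydronaphthalene-1,2,8a-triol (carbinol epimers) | CC[C@H](C)[C@@H]1[C@](C)(C(O)C#C)[C@H]2[C@H](C)C[C@@](C)(O[Si](CC)(CC)CC)C[C@]2(O)[C@@H](O)[C@@]1(C)O | intermediate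
23 | (1S,2S,3R,4S,4aR,5R,7R,8aR)-3-[(2S)-butan-2-yl]-4-(1-hydroxyprop-2-yn-1-yl)-2,4,5,7-tetramethyldecahydronaphthalene-1,2,7,8a-tetrol (carbinol epimers) | CC[C@H](C)[C@@H]1[C@](C)(C(O)C#C)[C@H]2[C@H](C)C[C@@](C)(O)C[C@]2(O)[C@@H](O)[C@@]1(C)O | intermediate
24 | (2S,3R,4S,4aR,5R,7R,8aR)-3-[(2S)-butan-2-yl]-2,7,8a-trihydroxy-2,4,5,7-tetramethyl-4-(prop-2-ynoyl)octahydronaphthalen-1(2H)-one | CC[C@H](C)[C@@H]1[C@](C)(C(=O)C#C)[C@H]2[C@H](C)C[C@@](C)(O)C[C@]2(O)C(=O)[C@@]1(C)O | intermediate
25 | (2S,3R,4S,4aR,5R,7R,8aR)-3-[(2S)-butan-2-yl]-2,7,8a-trihydroxy-4-[(2E)-3-methoxyprop-2-enoyl]-2,4,5,7-tetramethyloctahydronaphthalen-1(2H)-one | CC[C@H](C)[C@@H]1[C@](C)(C(=O)/C=C/OC)[C@H]2[C@H](C)C[C@@](C)(O)C[C@]2(O)C(=O)[C@@]1(C)O | target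

**Step count and risks**

Total steps: 16. Longest linear sequence: 13 steps (steps 1–5 and 9–16).

Most likely to fail, riskiest first:

Step 12. The ene step may abstract a hydrogen of the C2 methyl group instead of C8a–H, which would shift the double bond out of the ring and put the oxygen on C1. Fallback from 18 back to 20, by a carbonyl route instead of an ene shift: dihydroxylation of the C1=C2 alkene with catalytic OsO4 and N-methylmorpholine N-oxide, expected on the face away from the pseudo-axial sec-butyl group, should give the C1,C2-cis-diol F1. IBX oxidation of its secondary hydroxyl should give the C2-hydroxy C1-ketone F2. This ketone can enolise only towards C8a and the aldehyde has no α-hydrogen, so KN(SiMe3)2 (2.2 equiv) followed by PhNTf2 should give the C1(8a)-enol triflate F3. Reduction with Pd(OAc)2, PPh3, HCO2H and Bu3N then rejoins the route at 20.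

Step 9. The phosphonate anion may fail to discriminate between the two aldehyde groups (wrong-end or double olefination), or may trigger base-induced loss of the β-silyloxy group. Fallback from 5 to 15, with the two ends differentiated by oxidation level: Baeyer–Villiger oxidation of 5 (m-CPBA, NaHCO3), in which the methylene remote from the electron-poor silyloxy carbon should migrate, gives the seven-membered lactone F4. Reduction with i-Bu2AlH at −78 °C gives the lactol F5, which carries a single aldehyde at C8a in its open form. Olefination with two equivalents of lithiated 14 gives the dienol F6, and IBX oxidation of its primary alcohol rejoins the route at 15.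

Step 1. The ketol may dehydrate to the enone under the amine–acid catalysis, or the selection between the two acetyl arms may be incomplete. Fallback from 1 and 2 to 4, accepting the dehydration and reinstalling the hydroxyl: the same catalyst system is run on to the condensation product, the enone (5R)-3,5-dimethylcyclohex-2-en-1-one F7. Nucleophilic epoxidation (H2O2, NaOH, MeOH, 0 °C), with attack anti to the C5 methyl, gives the epoxy ketone F8. Reductive opening of the α,β-epoxy ketone with SmI2 (THF/MeOH, −78 °C) returns the β-hydroxy ketone 4 with the hydroxyl trans to the C5 methyl.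

Further compounds
F1 | step 12 | C1,C2-cis-diol of 18 (target numbering): 2-[(2S)-butan-2-yl]-3,4-dihydroxy-1,3,6,8-tetramethyl-6-[(triethylsilyl)oxy]decahydronaphthalene-1-carbaldehyde, both hydroxyls on the face of the C4 methyl, other centres as in 18 | CC[C@H](C)[C@@H]1[C@](C)(C=O)[C@H]2[C@H](C)C[C@@](C)(O[Si](CC)(CC)CC)C[C@@H]2[C@@H](O)[C@@]1(C)O
F2 | step 12 | C2-hydroxy C1-ketone (target numbering): 2-[(2S)-butan-2-yl]-3-hydroxy-1,3,6,8-tetramethyl-4-oxo-6-[(triethylsilyl)oxy]decahydronaphthalene-1-carbaldehyde, centres as in F1 | CC[C@H](C)[C@@H]1[C@](C)(C=O)[C@H]2[C@H](C)C[C@@](C)(O[Si](CC)(CC)CC)C[C@@H]2C(=O)[C@@]1(C)O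
F3 | step 12 | C1(8a)-enol triflate (target numbering): 7-[(2S)-butan-2-yl]-8-formyl-6-hydroxy-2,4,6,8-tetramethyl-2-[(triethylsilyl)oxy]-1,2,3,4,4a,6,7,8-octahydronaphthalen-5-yl trifluoromethanesulfonate (the octalin numbered afresh; centres as in 20) | CC[C@H](C)[C@@H]1[C@](C)(C=O)[C@H]2[C@H](C)C[C@@](C)(O[Si](CC)(CC)CC)CC2=C(OS(=O)(=O)C(F)(F)F)[C@@]1(C)O
F4 | step 9 | (4R,6R)-4,6-dimethyl-4-[(triethylsilyl)oxy]oxepan-2-one | C1[C@H](C)C[C@@](C)(O[Si](CC)(CC)CC)CC(=O)O1
F5 | step 9 | (4R,6R)-4,6-dimethyl-4-[(triethylsilyl)oxy]oxepan-2-ol (anomers, in equilibrium with the open hydroxy aldehyde) | C1[C@H](C)C[C@@](C)(O[Si](CC)(CC)CC)CC(O)O1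
F6 | step 9 | (2R,4S,6E,8E,10S)-2,4,8,10-tetramethyl-4-[(triethylsilyl)oxy]dodeca-6,8-dien-1-ol | OC[C@H](C)C[C@@](C)(O[Si](CC)(CC)CC)C/C=C/C(/C)=C/[C@@H](C)CC
F7 | step 1 | (5R)-3,5-dimethylcyclohex-2-en-1-one | C1[C@H](C)CC(C)=CC1=O
F8 | step 1 | (1R,4R,6R)-4,6-dimethyl-7-oxabicyclo[4.1.0]heptan-2-one | C1[C@H](C)C[C@@]2(C)O[C@H]2C1=O
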